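**Strategy**

Everything rests on cutting the bond between C4, the benzylic ring CH of the tetralin that carries the side chain, and C11, the side-chain CH(CH3) (serrulatane numbering). Because C4 is benzylic and sits next to the aromatic ring, its carbinol carbamate can be lithiated and used as a chiral carbenoid: it captures the complete side chain, held as a C11 secondary boronic ester, and a 1,2-metallate shift joins the halves and fixes C4 and C11 by reagent control in one operation; stereoretentive protodeboronation then leaves the C4–H. The precursor is a cis-4-methyl-1-tetralol carbamate whose aryl chloride is the latent carboxyl group and whose methyl ether masks the phenol.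

Key step: step 11

Remark: serrulatane numbering is used for the target (C1 = ring CH–CH3, C4 = ring CH bearing the side chain, C6 = C–CO2H, C8 = C–OH, C11 = side-chain CH(CH3) at the ring, C15 = CH(CH3)CH2O); compounds 1 and 7, (+)-sparteine and ethyl 2,4,6-triisopropylbenzoate are taken as purchasable.

**Route**

Step 1
Reactants: 1 1-(4-chloro-2-methoxyphenyl)ethan-1-one
Product: 2 (E)-4-(4-chloro-2-methoxyphenyl)pent-3-enoic acid
Conditions: Ph3P+CH2CH2CO2H Br−, NaHMDS (2.2 equiv), THF, 0 °C → rt; aq HCl; crystallise the E isomer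
Reagents that add atoms: (2-carboxyethyl)triphenylphosphonium bromide, OC(=O)CC[P+](c1ccccc1)(c1ccccc1)c1ccccc1.[Br-]
Why: Wittig olefination of the aryl methyl ketone with the carboxylate ylide should give the β,γ-unsaturated acid directly, the E isomer being secured by crystallisation, and no stereocentre is formed.

Step 2
Reactants: 2 (E)-4-(4-chloro-2-methoxyphenyl)pent-3-enoic acid
Product: 3 (R)-4-(4-chloro-2-methoxyphenyl)pentanoic acid
Conditions: [Ir(cod)(SIPHOX)]BArF (1 mol%, ligand enantiomer that delivers the 4R acid), H2 (6 atm), Et3N (0.5 equiv), MeOH, rt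
Reagents that add atoms: none
Why: Carboxy-directed iridium-catalysed asymmetric hydrogenation of (E)-4-aryl-pent-3-enoic acids sets the benzylic methyl centre (later C1) by catalyst control, and the aryl chloride is inert to the catalyst.

Step 3
Reactants: 3 (R)-4-(4-chloro-2-methoxyphenyl)pentanoic acid
Product: 4 (R)-7-chloro-5-methoxy-4-methyl-3,4-dihydronaphthalen-1(2H)-one
Conditions: Eaton's reagent (P2O5/MeSO3H), 50 °C
Reagents that add atoms: none
Why: Intramolecular Friedel–Crafts acylation can close only at the single free position ortho to the chain, the methyl ether and aryl chloride tolerate the medium, and the non-enolisable benzylic stereocentre is untouched.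

Step 4
Reactants: 4 (R)-7-chloro-5-methoxy-4-methyl-3,4-dihydronaphthalen-1(2H)-one
Product: 5 (1S,4R)-7-chloro-5-methoxy-4-methyl-1,2,3,4-tetrahydronaphthalen-1-ol
Conditions: RuCl[(S,S)-TsDPEN](p-cymene) (1 mol%), HCO2H/Et3N (5:2), rt
Reagents that add atoms: none
Why: Noyori asymmetric transfer hydrogenation of 1-tetralones with the (S,S) catalyst should give the (S)-carbinol under catalyst control, which is the cis isomer relative to the remote methyl group.

Step 5
Reactants: 5 (1S,4R)-7-chloro-5-methoxy-4-methyl-1,2,3,4-tetrahydronaphthalen-1-ol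
Product: 6 (1S,4R)-7-chloro-5-methoxy-4-methyl-1,2,3,4-tetrahydronaphthalen-1-yl N,N-diisopropylcarbamate
Conditions: iPr2NCOCl, Et3N, CH2Cl2, reflux
Reagents that add atoms: N,N-diisopropylcarbamoyl chloride, CC(C)N(C(C)C)C(=O)Cl
Why: O-carbamoylation under basic, non-ionising conditions keeps the benzylic configuration and installs the group that directs lithiation and later leaves in step 11.

Step 6
Reactants: 7 (S)-4-benzyl-3-propanoyl-1,3-oxazolidin-2-one
Product: 9 (S)-4-benzyl-3-[(R)-2-methylpent-4-enoyl]-1,3-oxazolidin-2-one, via sodium Z-enolate 8 (not isolated)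
Conditions: NaHMDS, THF, −78 °C; allyl iodide, −78 → −45 °C
Reagents that add atoms: allyl iodide, C=CCI
Why: Evans asymmetric alkylation, in which the chelated Z-enolate is allylated on the face opposite the benzyl group, sets the later C15 centre as R.

Step 7
Reactants: 9 (S)-4-benzyl-3-[(R)-2-methylpent-4-enoyl]-1,3-oxazolidin-2-one
Product: 10 (R)-2-methylpent-4-en-1-ol
Conditions: LiBH4, H2O (1 equiv), Et2O, 0 °C
Reagents that add atoms: none
Why: Reductive cleavage of the N-acyl oxazolidinone with LiBH4 releases the primary alcohol without touching the α-stereocentre or the alkene.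

Step 8
Reactants: 10 (R)-2-methylpent-4-en-1-ol
Product: 11 (R)-tert-butyldimethyl[(2-methylpent-4-en-1-yl)oxy]silane
Conditions: TBSCl, imidazole, CH2Cl2, rt
Reagents that add atoms: tert-butyldimethylsilyl chloride, CC(C)(C)[Si](C)(C)Cl
Why: Standard silylation gives an ether that tolerates the organolithium and boron chemistry ahead and is removed in step 12.

Step 9
Reactants: 11 (R)-tert-butyldimethyl[(2-methylpent-4-en-1-yl)oxy]silane
Product: 12 (R)-tert-butyldimethyl{[2-methyl-5-(4,4,5,5-tetramethyl-1,3,2-dioxaborolan-2-yl)pentyl]oxy}silane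
Conditions: HBpin, [Ir(cod)Cl]2 (1.5 mol%), dppe (3 mol%), CH2Cl2, rt
Reagents that add atoms: pinacolborane, [H]B1OC(C)(C)C(C)(C)O1
Why: Iridium-catalysed hydroboration of the terminal alkene is anti-Markovnikov and leaves the silyl ether and the stereocentre untouched.

Step 10
Reactants: 12 (R)-tert-butyldimethyl{[2-methyl-5-(4,4,5,5-tetramethyl-1,3,2-dioxaborolan-2-yl)pentyl]oxy}silane
Product: 14 tert-butyldimethyl{[(2R,6S)-2-methyl-6-(4,4,5,5-tetramethyl-1,3,2-dioxaborolan-2-yl)heptyl]oxy}silane, via boronate complex 13 (not isolated)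
Conditions: ethyl 2,4,6-triisopropylbenzoate, (+)-sparteine, sBuLi, Et2O, −78 °C, 5 h; 12, −78 °C, 1 h; then reflux, 16 h
Reagents that add atoms: ethyl 2,4,6-triisopropylbenzoate, CCOC(=O)c1c(C(C)C)cc(C(C)C)cc1C(C)C
Why: Reagent-controlled lithiation–borylation homologation, in which the (+)-sparteine-derived (R)-lithiated ethyl benzoate adds to boron with retention and the primary alkyl group migrates with inversion, sets the later C11 centre as S independently of the existing centre.

Step 11
Reactants: 6 (1S,4R)-7-chloro-5-methoxy-4-methyl-1,2,3,4-tetrahydronaphthalen-1-yl N,N-diisopropylcarbamate; 14 tert-butyldimethyl{[(2R,6S)-2-methyl-6-(4,4,5,5-tetramethyl-1,3,2-dioxaborolan-2-yl)heptyl]oxy}silane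
Product: 17 2-{(1S,4R)-1-[(2S,6R)-7-(tert-butyldimethylsilyloxy)-6-methylheptan-2-yl]-7-chloro-5-methoxy-4-methyl-1,2,3,4-tetrahydronaphthalen-1-yl}-4,4,5,5-tetramethyl-1,3,2-dioxaborolane, via lithiated carbamate 15 (not isolated), via boronate complex 16 (not isolated)
Conditions: 6, sBuLi, Et2O, −78 °C, 1 h; 14, −78 °C, 2 h; MgBr2·OEt2/MeOH, −78 °C → rt, 16 h
Reagents that add atoms: none
Why: Lithiation–borylation with 1,2-metallate rearrangement: sBuLi removes the carbinol hydrogen of the benzylic carbamate with retention to give the configurationally stable α-oxy benzyllithium 15, which adds to the boron of 14 with retention to give ate complex 16, and MgBr2/MeOH then triggers the anti-periplanar 1,2-shift of the secondary alkyl group with loss of the carbamate, that is inversion at the benzylic carbon and retention at the migrating carbon. The closest known reaction type is the coupling of lithiated secondary benzylic carbamates with secondary pinacol boronic esters to give tertiary boronic esters next to a tertiary centre, and no ring is closed. The quaternary benzylic centre (later C4) is controlled by the carbinol configuration of 6 set in step 4, and the adjacent CH(CH3) centre (C11) is carried over unchanged from 14 as set in step 10, so both are under reagent control and independent of the remote ring methyl centre. The step needs deprotonation α to the carbamate in preference to ortho-lithiation beside Cl or OMe, which the benzylic, dipole-stabilised position should secure in diamine-free Et2O at −78 °C, and it needs ate-complex formation with a hindered partner to be productive, which the MgBr2/MeOH additive supports by speeding migration and quenching any dissociated carbanion.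

Step 12
Reactants: 17 2-{(1S,4R)-1-[(2S,6R)-7-(tert-butyldimethylsilyloxy)-6-methylheptan-2-yl]-7-chloro-5-methoxy-4-methyl-1,2,3,4-tetrahydronaphthalen-1-yl}-4,4,5,5-tetramethyl-1,3,2-dioxaborolane
Product: 19 (2R,6S)-6-[(1S,4R)-7-chloro-5-methoxy-4-methyl-1,2,3,4-tetrahydronaphthalen-1-yl]-2-methylheptan-1-ol, via silyl ether 18 (not isolated)
Conditions: TBAF·3H2O (excess), toluene, 50 °C; then THF, rt
Reagents that add atoms: none
Why: Fluoride-promoted protodeboronation of tertiary benzylic pinacol boronic esters replaces boron by hydrogen with retention, which fixes C4 as S, and the same reagent removes the TBS group.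

Step 13
Reactants: 19 (2R,6S)-6-[(1S,4R)-7-chloro-5-methoxy-4-methyl-1,2,3,4-tetrahydronaphthalen-1-yl]-2-methylheptan-1-ol
Product: 20 (2R,6S)-6-[(1S,4R)-7-chloro-5-methoxy-4-methyl-1,2,3,4-tetrahydronaphthalen-1-yl]-2-methylheptyl 3-phenylpropanoate
Conditions: PhCH2CH2COCl, pyridine, CH2Cl2, 0 °C → rt
Reagents that add atoms: 3-phenylpropanoyl chloride, O=C(Cl)CCc1ccccc1
Why: Acylation of the unhindered primary alcohol with the acid chloride is straightforward because nothing else in 19 is nucleophilic.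

Step 14
Reactants: 20 (2R,6S)-6-[(1S,4R)-7-chloro-5-methoxy-4-methyl-1,2,3,4-tetrahydronaphthalen-1-yl]-2-methylheptyl 3-phenylpropanoate
Product: 21 (5R,8S)-4-methoxy-5-methyl-8-[(2S,6R)-6-methyl-7-(3-phenylpropanoyloxy)heptan-2-yl]-5,6,7,8-tetrahydronaphthalene-2-carboxylic acid
Conditions: NiCl2(PPh3)2 (10 mol%), PPh3 (20 mol%), Mn, Et4NI (10 mol%), CO2 (1 atm), DMI, rt; then aq HCl
Reagents that add atoms: carbon dioxide, O=C=O
Why: Nickel-catalysed reductive carboxylation of aryl chlorides with CO2 and manganese runs at room temperature under neutral conditions that the alkyl ester and aryl ether tolerate, and the chloride is flanked only by hydrogens.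

Step 15
Reactants: 21 (5R,8S)-4-methoxy-5-methyl-8-[(2S,6R)-6-methyl-7-(3-phenylpropanoyloxy)heptan-2-yl]-5,6,7,8-tetrahydronaphthalene-2-carboxylic acid
Product: 22 (5R,8S)-4-hydroxy-5-methyl-8-[(2S,6R)-6-methyl-7-(3-phenylpropanoyloxy)heptan-2-yl]-5,6,7,8-tetrahydronaphthalene-2-carboxylic acid
Conditions: BBr3, CH2Cl2, −78 → 0 °C; H2O
Reagents that add atoms: none
Why: Lewis-acid cleavage of the aryl methyl ether with BBr3 at low temperature should be faster than attack on the alkyl ester, and no stereocentre is involved.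

**Compound list**

1 | 1-(4-chloro-2-methoxyphenyl)ethan-1-one | CC(=O)c1ccc(Cl)cc1OC | starting material
2 | (E)-4-(4-chloro-2-methoxyphenyl)pent-3-enoic acid | C/C(=C\CC(=O)O)c1ccc(Cl)cc1OC | intermediate
3 | (R)-4-(4-chloro-2-methoxyphenyl)pentanoic acid | C[C@H](CCC(=O)O)c1ccc(Cl)cc1OC | intermediate
4 | (R)-7-chloro-5-methoxy-4-methyl-3,4-dihydronaphthalen-1(2H)-one | C[C@@H]1CCC(=O)c2cc(Cl)cc(OC)c21 | intermediate
5 | (1S,4R)-7-chloro-5-methoxy-4-methyl-1,2,3,4-tetrahydronaphthalen-1-ol (cis) | C[C@@H]1CC[C@H](O)c2cc(Cl)cc(OC)c21 | intermediate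
6 | (1S,4R)-7-chloro-5-methoxy-4-methyl-1,2,3,4-tetrahydronaphthalen-1-yl N,N-diisopropylcarbamate | C[C@@H]1CC[C@H](OC(=O)N(C(C)C)C(C)C)c2cc(Cl)cc(OC)c21 | intermediate
7 | (S)-4-benzyl-3-propanoyl-1,3-oxazolidin-2-one | CCC(=O)N1[C@@H](Cc2ccccc2)COC1=O | starting material
8 | sodium Z-enolate of 7 | [Na+].C/C=C(\[O-])N1[C@@H](Cc2ccccc2)COC1=O | intermediate (not isolated)
9 | (S)-4-benzyl-3-[(R)-2-methylpent-4-enoyl]-1,3-oxazolidin-2-one | C=CC[C@@H](C)C(=O)N1[C@@H](Cc2ccccc2)COC1=O | intermediate
10 | (R)-2-methylpent-4-en-1-ol | C=CC[C@@H](C)CO | intermediate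
11 | (R)-tert-butyldimethyl[(2-methylpent-4-en-1-yl)oxy]silane | C=CC[C@@H](C)CO[Si](C)(C)C(C)(C)C | intermediate
12 | (R)-tert-butyldimethyl{[2-methyl-5-(4,4,5,5-tetramethyl-1,3,2-dioxaborolan-2-yl)pentyl]oxy}silane | CC1(C)OB(CCC[C@@H](C)CO[Si](C)(C)C(C)(C)C)OC1(C)C | intermediate
13 | lithium boronate complex of 12 with (R)-1-lithioethyl 2,4,6-triisopropylbenzoate (boron in place of lithium, retention) | [Li+].C[C@H](OC(=O)c1c(C(C)C)cc(C(C)C)cc1C(C)C)[B-]2(CCC[C@@H](C)CO[Si](C)(C)C(C)(C)C)OC(C)(C)C(C)(C)O2 | intermediate (not isolated)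
14 | tert-butyldimethyl{[(2R,6S)-2-methyl-6-(4,4,5,5-tetramethyl-1,3,2-dioxaborolan-2-yl)heptyl]oxy}silane | C[C@@H](CCC[C@@H](C)CO[Si](C)(C)C(C)(C)C)B1OC(C)(C)C(C)(C)O1 | intermediate
15 | 1-lithio derivative of carbamate 6 (lithium in place of the carbinol hydrogen, configuration retained) | C[C@@H]1CC[C@]([Li])(OC(=O)N(C(C)C)C(C)C)c2cc(Cl)cc(OC)c21 | intermediate (not isolated)
16 | lithium boronate complex of 15 and 14 (boron in place of lithium, retention) | [Li+].C[C@@H]1CC[C@]([B-]3([C@@H](C)CCC[C@@H](C)CO[Si](C)(C)C(C)(C)C)OC(C)(C)C(C)(C)O3)(OC(=O)N(C(C)C)C(C)C)c2cc(Cl)cc(OC)c21 | intermediate (not isolated)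
17 | 2-{(1S,4R)-1-[(2S,6R)-7-(tert-butyldimethylsilyloxy)-6-methylheptan-2-yl]-7-chloro-5-methoxy-4-methyl-1,2,3,4-tetrahydronaphthalen-1-yl}-4,4,5,5-tetramethyl-1,3,2-dioxaborolane | C[C@@H]1CC[C@@](B3OC(C)(C)C(C)(C)O3)([C@@H](C)CCC[C@@H](C)CO[Si](C)(C)C(C)(C)C)c2cc(Cl)cc(OC)c21 | intermediate
18 | tert-butyl{[(2R,6S)-6-[(1S,4R)-7-chloro-5-methoxy-4-methyl-1,2,3,4-tetrahydronaphthalen-1-yl]-2-methylheptyl]oxy}dimethylsilane | C[C@@H]1CC[C@@H]([C@@H](C)CCC[C@@H](C)CO[Si](C)(C)C(C)(C)C)c2cc(Cl)cc(OC)c21 | intermediate (not isolated)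
19 | (2R,6S)-6-[(1S,4R)-7-chloro-5-methoxy-4-methyl-1,2,3,4-tetrahydronaphthalen-1-yl]-2-methylheptan-1-ol | C[C@@H]1CC[C@@H]([C@@H](C)CCC[C@@H](C)CO)c2cc(Cl)cc(OC)c21 | intermediate
20 | (2R,6S)-6-[(1S,4R)-7-chloro-5-methoxy-4-methyl-1,2,3,4-tetrahydronaphthalen-1-yl]-2-methylheptyl 3-phenylpropanoate | C[C@@H]1CC[C@@H]([C@@H](C)CCC[C@@H](C)COC(=O)CCc3ccccc3)c2cc(Cl)cc(OC)c21 | intermediate
21 | (5R,8S)-4-methoxy-5-methyl-8-[(2S,6R)-6-methyl-7-(3-phenylpropanoyloxy)heptan-2-yl]-5,6,7,8-tetrahydronaphthalene-2-carboxylic acid | C[C@@H]1CC[C@@H]([C@@H](C)CCC[C@@H](C)COC(=O)CCc3ccccc3)c2cc(C(=O)O)cc(OC)c21 | intermediate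
22 | (5R,8S)-4-hydroxy-5-methyl-8-[(2S,6R)-6-methyl-7-(3-phenylpropanoyloxy)heptan-2-yl]-5,6,7,8-tetrahydronaphthalene-2-carboxylic acid (CNP0511546.1; 1R,4S,11S,15R in serrulatane numbering) | C[C@@H]1CC[C@@H]([C@@H](C)CCC[C@@H](C)COC(=O)CCc3ccccc3)c2cc(C(=O)O)cc(O)c21 | target

**Step count and risks**

Total steps: 15. Longest linear sequence: 10 steps (1–5, then 11–15; the side-chain branch 6–10, then 11–15, is equally long).

Steps most likely to fail:

1. Step 11. Ate-complex formation between the tertiary benzyllithium and the hindered secondary boronic ester may be slow or reversible, so that the lithiated carbamate decomposes or stereochemical fidelity at the benzylic carbon is lost. The fallback sets out from 12 and 6 and comes back at 17. Vinylidene homologation of 12 (vinyl bromide, LiTMP, THF, low temperature) would give the alkenyl boronic ester (R)-tert-butyldimethyl{[2-methyl-6-(4,4,5,5-tetramethyl-1,3,2-dioxaborolan-2-yl)hept-6-en-1-yl]oxy}silane F1. Lithiation–borylation of 6 with this flatter and better-migrating sp2 partner, under the conditions of step 11, would give the tertiary allylic boronic ester 2-{(1S,4R)-1-[(6R)-7-(tert-butyldimethylsilyloxy)-6-methylhept-1-en-2-yl]-7-chloro-5-methoxy-4-methyl-1,2,3,4-tetrahydronaphthalen-1-yl}-4,4,5,5-tetramethyl-1,3,2-dioxaborolane F2 with the same sense at the benzylic carbon. Catalyst-controlled hydrogenation of its 1,1-disubstituted alkene (chiral Ir–P,N catalyst, H2) would then set C11 and deliver 17, with the diastereomers to be separated if needed.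

2. Step 14. Oxidative addition to the electron-rich, lipophilic aryl chloride may be slow, or the aryl–nickel species may be protonated to the arene instead of capturing CO2. The fallback sets out from 20 and comes back at 21. Suzuki–Miyaura vinylation (potassium vinyltrifluoroborate, Pd(OAc)2/SPhos, K2CO3, dioxane/H2O, 80 °C) would give the styrene (2R,6S)-6-[(1S,4R)-7-ethenyl-5-methoxy-4-methyl-1,2,3,4-tetrahydronaphthalen-1-yl]-2-methylheptyl 3-phenylpropanoate F3. Lemieux–Johnson cleavage (OsO4 cat., NaIO4, 2,6-lutidine, dioxane/H2O) would give the aldehyde (2R,6S)-6-[(1S,4R)-7-formyl-5-methoxy-4-methyl-1,2,3,4-tetrahydronaphthalen-1-yl]-2-methylheptyl 3-phenylpropanoate F4. Pinnick oxidation (NaClO2, NaH2PO4, 2-methyl-2-butene, tBuOH/H2O) would then give 21.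

3. Step 15. Coordination of BBr3 to the alkyl ester and bromide attack may cleave the 3-phenylpropanoate in competition with the aryl methyl ether. The fallback sets out from 19 and comes back at 22, moving the demethylation to a stage without an ester. Thiolate demethylation of 19 (NaSEt, DMF, 110 °C) would give the phenol (5S,8R)-3-chloro-5-[(2S,6R)-7-hydroxy-6-methylheptan-2-yl]-8-methyl-5,6,7,8-tetrahydronaphthalen-1-ol F5. Acylation of both hydroxyl groups (3-phenylpropanoyl chloride, Et3N, DMAP, CH2Cl2) would give the bis-ester (2R,6S)-6-[(1S,4R)-7-chloro-4-methyl-5-(3-phenylpropanoyloxy)-1,2,3,4-tetrahydronaphthalen-1-yl]-2-methylheptyl 3-phenylpropanoate F6. Nickel-catalysed carboxylation as in step 14 would give the acid (5R,8S)-5-methyl-8-[(2S,6R)-6-methyl-7-(3-phenylpropanoyloxy)heptan-2-yl]-4-(3-phenylpropanoyloxy)-5,6,7,8-tetrahydronaphthalene-2-carboxylic acid F7. Chemoselective aminolysis of the more reactive aryl ester (pyrrolidine, THF, 0 °C → rt) would then release 22.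

**Further compounds**

F1 | step 11 | (R)-tert-butyldimethyl{[2-methyl-6-(4,4,5,5-tetramethyl-1,3,2-dioxaborolan-2-yl)hept-6-en-1-yl]oxy}silane | C=C(CCC[C@@H](C)CO[Si](C)(C)C(C)(C)C)B1OC(C)(C)C(C)(C)O1
F2 | step 11 | 2-{(1S,4R)-1-[(6R)-7-(tert-butyldimethylsilyloxy)-6-methylhept-1-en-2-yl]-7-chloro-5-methoxy-4-methyl-1,2,3,4-tetrahydronaphthalen-1-yl}-4,4,5,5-tetramethyl-1,3,2-dioxaborolane | C[C@@H]1CC[C@@](B3OC(C)(C)C(C)(C)O3)(C(=C)CCC[C@@H](C)CO[Si](C)(C)C(C)(C)C)c2cc(Cl)cc(OC)c21
F3 | step 14 | (2R,6S)-6-[(1S,4R)-7-ethenyl-5-methoxy-4-methyl-1,2,3,4-tetrahydronaphthalen-1-yl]-2-methylheptyl 3-phenylpropanoate | C[C@@H]1CC[C@@H]([C@@H](C)CCC[C@@H](C)COC(=O)CCc3ccccc3)c2cc(C=C)cc(OC)c21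
F4 | step 14 | (2R,6S)-6-[(1S,4R)-7-formyl-5-methoxy-4-methyl-1,2,3,4-tetrahydronaphthalen-1-yl]-2-methylheptyl 3-phenylpropanoate | C[C@@H]1CC[C@@H]([C@@H](C)CCC[C@@H](C)COC(=O)CCc3ccccc3)c2cc(C=O)cc(OC)c21
F5 | step 15 | (5S,8R)-3-chloro-5-[(2S,6R)-7-hydroxy-6-methylheptan-2-yl]-8-methyl-5,6,7,8-tetrahydronaphthalen-1-ol | C[C@@H]1CC[C@@H]([C@@H](C)CCC[C@@H](C)CO)c2cc(Cl)cc(O)c21
F6 | step 15 | (2R,6S)-6-[(1S,4R)-7-chloro-4-methyl-5-(3-phenylpropanoyloxy)-1,2,3,4-tetrahydronaphthalen-1-yl]-2-methylheptyl 3-phenylpropanoate | C[C@@H]1CC[C@@H]([C@@H](C)CCC[C@@H](C)COC(=O)CCc3ccccc3)c2cc(Cl)cc(OC(=O)CCc3ccccc3)c21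
F7 | step 15 | (5R,8S)-5-methyl-8-[(2S,6R)-6-methyl-7-(3-phenylpropanoyloxy)heptan-2-yl]-4-(3-phenylpropanoyloxy)-5,6,7,8-tetrahydronaphthalene-2-carboxylic acid | C[C@@H]1CC[C@@H]([C@@H](C)CCC[C@@H](C)COC(=O)CCc3ccccc3)c2cc(C(=O)O)cc(OC(=O)CCc3ccccc3)c21
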